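**Retrosynthetic overview**
- The target is cut last at the aryl–CH2 bond: chromanol half + pyranone half + a one-carbon iminium salt (Mannich/conjugate-addition methylene bridge).
- The chromanol half comes from 3-prenylphloroacetophenone by one oxidative cyclisation that makes the C3–O bond (stereocentre) and the O1–C2 ring bond in one flask; this is the key step.
- 3-Prenylphloroacetophenone comes from 2,4,6-trihydroxyacetophenone and prenyl bromide (C-prenylation).
- The pyranone half comes from the silyl enol ether of pentan-3-one and malonyl dichloride.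
- Ring order: benzene ring bought; pyranone ring (step 2); dihydropyran ring of the chroman (step 4); the two halves are joined last (step 5).

Assumption: the single stereocentre (chroman C3) is R, as encoded in the SMILES, and the 4-hydroxy-2-pyranone tautomer drawn is the one meant.

Ligand in step 4: BHA = trans-N,N'-dihydroxy-N,N'-bis(2,2-diphenylacetyl)cyclohexane-1,2-diamine. Locants in 8 are acetophenone locants (acetyl on C1, prenyl on C3); locants in 10 and 13 are chroman locants.

**Step 1**
Reactants: 1 pentan-3-one
Product: 2 (Z)-3-(trimethylsilyloxy)pent-2-ene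
Conditions: TMSOTf, Et3N, CH2Cl2, 0 °C
Reagents that add atoms: trimethylsilyl trifluoromethanesulfonate, C[Si](C)(C)OS(=O)(=O)C(F)(F)F
Why: Soft enolisation and O-silylation of a symmetric ketone (silyl enol ether formation), so there is no regiochemical issue, and the Z-major geometric mixture converges in step 2.

**Step 2**
Reactants: 2 (Z)-3-(trimethylsilyloxy)pent-2-ene, 3 malonyl dichloride
Product: 5 6-ethyl-4-hydroxy-5-methyl-2H-pyran-2-one, via 4-methyl-3,5-dioxoheptanoyl chloride 4 (not isolated)
Conditions: Et2O, −78 °C → rt, 12 h; filter the precipitate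
Reagents that add atoms: none
Why: C-acylation of the silyl enol ether by one acid chloride followed by enol-lactonisation onto the second (the known silyl enol ether/malonyl dichloride route to 4-hydroxy-2-pyranones) can give only this substitution pattern from a symmetric ketone.

**Step 3**
Reactants: 6 1-(2,4,6-trihydroxyphenyl)ethan-1-one, 7 1-bromo-3-methylbut-2-ene
Product: 8 1-[2,4,6-trihydroxy-3-(3-methylbut-2-en-1-yl)phenyl]ethan-1-one
Conditions: DBU (1.0 equiv), 7 (0.9 equiv), THF, 0 °C → rt
Reagents that add atoms: none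
Why: Base-mediated C-prenylation of the ambident phloroglucinol phenolate, where the two free ring carbons are equivalent so only one mono-C-prenyl isomer can form, and a slight deficit of bromide limits bis-prenylation.

**Step 4 (key step)**
Reactants: 8 1-[2,4,6-trihydroxy-3-(3-methylbut-2-en-1-yl)phenyl]ethan-1-one
Product: 10 1-[(3R)-3,5,7-trihydroxy-2,2-dimethyl-3,4-dihydro-2H-chromen-6-yl]ethan-1-one, via (R)-epoxide 9 (not isolated)
Conditions: Hf(OtBu)4 (10 mol%), BHA (12 mol%, using the enantiomer that gives (R)-9), cumene hydroperoxide (1.3 equiv), DMPU (20 mol%), 4 Å MS, CH2Cl2/toluene 1:1, −20 °C → rt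
Reagents that add atoms: cumene hydroperoxide, CC(C)(OO)c1ccccc1
Why: Proposed new method: tetravalent hafnium held by the C2-symmetric bis-hydroxamate exchanges its remaining tert-butoxides for η2-cumyl peroxide and for the substrate, which chelates through the acetyl oxygen and the adjacent 2-aryloxide, so the metal peroxide sits at the same O–C–C–C–C=C distance from the prenyl alkene as in a bishomoallylic alkoxide and delivers oxygen intramolecularly to one alkene face, setting C3 as R in epoxide 9; the epoxide oxygen stays on the Lewis-acidic metal while the free 4-OH, the only flanking phenol able to reach the rear of the tertiary C–O bond, attacks in a 6-endo Markovnikov opening that closes the dihydropyran ring without breaking the C3–O bond, so R is retained; the closest known reaction type is the zirconium/hafnium bis-hydroxamic acid-catalysed hydroxyl-directed asymmetric epoxidation of homoallylic and bishomoallylic alcohols with cumene hydroperoxide, which has not been shown with a phenol as directing group or coupled to ring closure.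

**Step 5**
Reactants: 10 1-[(3R)-3,5,7-trihydroxy-2,2-dimethyl-3,4-dihydro-2H-chromen-6-yl]ethan-1-one, 5 6-ethyl-4-hydroxy-5-methyl-2H-pyran-2-one
Product: 13 6-ethyl-4-hydroxy-5-methyl-3-{[(3R)-6-acetyl-3,5,7-trihydroxy-2,2-dimethyl-3,4-dihydro-2H-chromen-8-yl]methyl}-2H-pyran-2-one (target), via Mannich base 11 (not isolated), via methylidene pyrandione 12 (not isolated)
Conditions: 5 (1.2 equiv), CH2=NMe2+ I− (1.2 equiv), CHCl3, rt, 1 h; then 10 (1.0 equiv), 50 °C
Reagents that add atoms: N,N-dimethylmethyleneiminium iodide (Eschenmoser's salt), C=[N+](C)C.[I-]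
Why: Mannich reaction at the acidic pyranone C3 gives 11, which loses dimethylamine to the methylidene dione 12, and Friedel–Crafts-type conjugate addition (Mannich–Michael, carba-Betti sequence) by C8, the only unsubstituted ring carbon of 10, forms the methylene bridge under conditions that do not touch C3.

**Compound list**
1 | pentan-3-one | CCC(=O)CC | starting material
2 | (Z)-3-(trimethylsilyloxy)pent-2-ene (Z-major mixture) | C/C=C(/CC)O[Si](C)(C)C | intermediate
3 | malonyl dichloride | O=C(Cl)CC(=O)Cl | starting material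
4 | 4-methyl-3,5-dioxoheptanoyl chloride (racemic, not isolated) | CCC(=O)C(C)C(=O)CC(=O)Cl | intermediate
5 | 6-ethyl-4-hydroxy-5-methyl-2H-pyran-2-one | CCc1oc(=O)cc(O)c1C | intermediate
6 | 1-(2,4,6-trihydroxyphenyl)ethan-1-one | CC(=O)c1c(O)cc(O)cc1O | starting material
7 | 1-bromo-3-methylbut-2-ene | CC(C)=CCBr | starting material
8 | 1-[2,4,6-trihydroxy-3-(3-methylbut-2-en-1-yl)phenyl]ethan-1-one | CC(=O)c1c(O)cc(O)c(CC=C(C)C)c1O | intermediate
9 | 1-(3-{[(2R)-3,3-dimethyloxiran-2-yl]methyl}-2,4,6-trihydroxyphenyl)ethan-1-one (not isolated) | CC(=O)c1c(O)cc(O)c(C[C@H]2OC2(C)C)c1O | intermediate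
10 | 1-[(3R)-3,5,7-trihydroxy-2,2-dimethyl-3,4-dihydro-2H-chromen-6-yl]ethan-1-one | CC(=O)c1c(O)cc2OC(C)(C)[C@H](O)Cc2c1O | intermediate
11 | 3-[(dimethylamino)methyl]-6-ethyl-4-hydroxy-5-methyl-2H-pyran-2-one (not isolated) | CCc1oc(=O)c(CN(C)C)c(O)c1C | intermediate
12 | 6-ethyl-5-methyl-3-methylidene-2H-pyran-2,4(3H)-dione (not isolated) | CCC1=C(C)C(=O)C(=C)C(=O)O1 | intermediate
13 | 6-ethyl-4-hydroxy-5-methyl-3-{[(3R)-6-acetyl-3,5,7-trihydroxy-2,2-dimethyl-3,4-dihydro-2H-chromen-8-yl]methyl}-2H-pyran-2-one | CCc1oc(=O)c(Cc2c(O)c(C(C)=O)c(O)c3c2OC(C)(C)[C@H](O)C3)c(O)c1C | target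

**Step count**
Total step count: 5. Longest linear sequence: 3 steps (1 → 2 → 5 → 13, or 6 → 8 → 10 → 13).

**Three steps most likely to fail**

Step 4, the proposed new step, is the largest risk. The substrate and product are both chelating polyphenols and may slow turnover. The hafnium peroxide could hydroxylate the ring instead of the alkene. Ring closure could go through the acetyl-flanked hydroxyl or in the 5-exo sense, giving an isomeric chromanol or a dihydrobenzofuran. The sense of induction of the ligand must be checked against authentic (R)-10.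

The fallback uses known chemistry, sets out from 6 and comes back to the route at 10, and fixes regiochemistry by construction. It replaces steps 3 and 4 with six operations.
- The 4-hydroxyl of 6 is alkylated with 3-chloro-3-methylbut-1-yne (DBU, CuCl2 cat., MeCN, 0 °C) to give 1-{2,6-dihydroxy-4-[(2-methylbut-3-yn-2-yl)oxy]phenyl}ethan-1-one F1.
- Heating in xylene at 140 °C (propargyl Claisen rearrangement, 1,5-hydrogen shift, oxa-6π closure; both ortho carbons are equivalent) gives 1-(5,7-dihydroxy-2,2-dimethyl-2H-chromen-6-yl)ethan-1-one F2 as a single regioisomer.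
- Ac2O, pyridine and DMAP give 6-acetyl-2,2-dimethyl-2H-chromene-5,7-diyl diacetate F3.
- Jacobsen–Katsuki epoxidation with (R,R)-(salen)MnCl (salen = N,N'-bis(3,5-di-tert-butylsalicylidene)cyclohexane-1,2-diamine dianion), NaOCl and 4-phenylpyridine N-oxide in CH2Cl2 at 0 °C gives (3R,4R)-6-acetyl-3,4-epoxy-2,2-dimethyl-3,4-dihydro-2H-chromene-5,7-diyl diacetate F4.
- Hydrogenolysis of the benzylic C4–O bond (H2, Pd/C, EtOAc) leaves C3 untouched and gives (3R)-6-acetyl-3-hydroxy-2,2-dimethyl-3,4-dihydro-2H-chromene-5,7-diyl diacetate F5.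
- K2CO3 in MeOH removes both acetates and delivers 10.

Step 5 is the second risk. Free pyranone can add to 12 to give the bis-pyranone methane, and 10 can be bridged to itself, so the cross-coupled product may be eroded.

The fallback sets out from 10 and comes back at 13, with the roles of the two halves reversed. Compound 10 is first treated with N,N-dimethylmethyleneiminium iodide (MeCN, rt, NaHCO3 work-up). This gives, at its only free ring carbon, the isolable phenolic Mannich base 1-[(3R)-8-[(dimethylamino)methyl]-3,5,7-trihydroxy-2,2-dimethyl-3,4-dihydro-2H-chromen-6-yl]ethan-1-one F6. Heating F6 with 5 in 1,4-dioxane at 100 °C expels dimethylamine to give the ortho-quinone methide (3R)-6-acetyl-3,5-dihydroxy-2,2-dimethyl-8-methylidene-3,4-dihydro-2H-chromen-7(8H)-one F7, which is trapped by C3 of the pyranone to give 13. No electrophilic pyranone species and no free nucleophilic arene are present, so neither homodimer can form.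

Step 3 is the third risk. C-prenylation competes with O-prenylation and bis-prenylation, and DBU can be alkylated, so the yield of 8 may be modest.

The fallback sets out from 6 and 7 and comes back at 8. K2CO3 in acetone at rt alkylates the most acidic 4-hydroxyl to give 1-{2,6-dihydroxy-4-[(3-methylbut-2-en-1-yl)oxy]phenyl}ethan-1-one F8. Montmorillonite K10 in CH2Cl2 at 0 °C then moves the prenyl group from oxygen to the ortho carbon (acid-clay 1,3-shift). Because F8 is symmetric, both ortho carbons lead to 8.

**Further compounds**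
F1 | step 4 | 1-{2,6-dihydroxy-4-[(2-methylbut-3-yn-2-yl)oxy]phenyl}ethan-1-one | CC(=O)c1c(O)cc(OC(C)(C)C#C)cc1O
F2 | step 4 | 1-(5,7-dihydroxy-2,2-dimethyl-2H-chromen-6-yl)ethan-1-one | CC(=O)c1c(O)cc2OC(C)(C)C=Cc2c1O
F3 | step 4 | 6-acetyl-2,2-dimethyl-2H-chromene-5,7-diyl diacetate | CC(=O)Oc1cc2OC(C)(C)C=Cc2c(OC(C)=O)c1C(C)=O
F4 | step 4 | (3R,4R)-6-acetyl-3,4-epoxy-2,2-dimethyl-3,4-dihydro-2H-chromene-5,7-diyl diacetate | CC(=O)Oc1cc2OC(C)(C)[C@@H]3O[C@@H]3c2c(OC(C)=O)c1C(C)=O
F5 | step 4 | (3R)-6-acetyl-3-hydroxy-2,2-dimethyl-3,4-dihydro-2H-chromene-5,7-diyl diacetate | CC(=O)Oc1cc2OC(C)(C)[C@H](O)Cc2c(OC(C)=O)c1C(C)=O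
F6 | step 5 | 1-[(3R)-8-[(dimethylamino)methyl]-3,5,7-trihydroxy-2,2-dimethyl-3,4-dihydro-2H-chromen-6-yl]ethan-1-one | CC(=O)c1c(O)c(CN(C)C)c2OC(C)(C)[C@H](O)Cc2c1O
F7 | step 5 | (3R)-6-acetyl-3,5-dihydroxy-2,2-dimethyl-8-methylidene-3,4-dihydro-2H-chromen-7(8H)-one | CC(=O)C1=C(O)C2=C(OC(C)(C)[C@H](O)C2)C(=C)C1=O
F8 | step 3 | 1-{2,6-dihydroxy-4-[(3-methylbut-2-en-1-yl)oxy]phenyl}ethan-1-one | CC(=O)c1c(O)cc(OCC=C(C)C)cc1O
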